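**Retrosynthetic overview**

1. Atom labels: ring A C1 (bears the ester carbonyl), C2 (aryl ether O), C3 (CHO), C4 (OH), C5 (H), C6 (CH3); ring B C1 (ester O), C2 (CH2O), C3 (OH), C4 (lactone C=O), C5 (lactol CH), C6 (ether O). The strategy rests on ring A being a 2,4-dioxygenated 6-methylbenzoate whose carboxyl carbon acylates the ring-B C1 oxygen, which is the folding pattern of an aryl 3,5,7-trioxooctanoate.
2. Late disconnections: the (R)-lactol by crystallization-induced transformation of the equilibrating hydroxyphthalide; the lactol ring from a ring-B ortho-formyl tert-butyl benzoate; the fumarate by esterification of the ring-B C2 CH2OH; the seven-membered ring by oxidative coupling of ring-A O2 to ring-B C6 after formylation of ring-A C3.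
3. Ring A: aldol aromatization of the ring-B aryl 3,5,7-trioxooctanoate (chain C2 onto C7, giving the ring-A C1–C6 bond); the triketo ester comes from a diketo-dioxinone-derived acylketene and the ring-B phenol.
4. Ring B: a purchased benzene ring, 3,5-bis(benzyloxy)benzaldehyde, whose symmetry fixes the position of the two carbons added by metalation.
5. Order of ring formation: ring B (bought), ring A (step 10), seven-membered dioxepinone ring (step 12), five-membered lactol ring (step 15).

Key step: step 10

Assumption: the lactol carbon is a hemiacetal that equilibrates through the open ortho-formyl acid, so its (R) configuration can be fixed only in the crystal; it is set last by crystallization-induced transformation, with cinchonidine or cinchonine as the base (a calibration run settles which).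

**Route**

Step 1
Reactants: 1 3,5-bis(benzyloxy)benzaldehyde
Product: 2 1,3-bis(benzyloxy)-5-(dimethoxymethyl)benzene
Conditions: HC(OMe)3, MeOH, p-TsOH·H2O (cat.), rt; then Et3N
Reagents that add atoms: trimethyl orthoformate, COC(OC)OC; methanol, CO
Why: Acid-catalysed acetalization with the orthoformate as water scavenger should mask the aldehyde as a base-stable dimethyl acetal for the organolithium steps.

Step 2
Reactants: 2 1,3-bis(benzyloxy)-5-(dimethoxymethyl)benzene
Product: 5 [2,6-bis(benzyloxy)-4-(dimethoxymethyl)phenyl]methanol, via aryllithium 3 (not isolated), via aldehyde 4 (not isolated)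
Conditions: n-BuLi, THF, 0 °C; DMF, 0 °C to rt; then MeOH, NaBH4, 0 °C
Reagents that add atoms: N,N-dimethylformamide, CN(C)C=O
Why: Directed ortho-metalation should occur at the carbon flanked by both benzyloxy groups (cooperative lithium coordination), DMF formylates the aryllithium, and hydride reduction of the crude aldehyde leaves the acetal untouched.

Step 3
Reactants: 5 [2,6-bis(benzyloxy)-4-(dimethoxymethyl)phenyl]methanol
Product: 6 tert-butyl{[2,6-bis(benzyloxy)-4-(dimethoxymethyl)benzyl]oxy}dimethylsilane
Conditions: TBSCl, imidazole, DMF, rt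
Reagents that add atoms: tert-butyldimethylsilyl chloride, CC(C)(C)[Si](C)(C)Cl
Why: Standard silylation of a primary alcohol gives an ether that should withstand the organolithium, hydrogenolysis, thermolysis, weak-base and oxidation steps that follow.

Step 4
Reactants: 6 tert-butyl{[2,6-bis(benzyloxy)-4-(dimethoxymethyl)benzyl]oxy}dimethylsilane
Product: 7 {[2,6-bis(benzyloxy)-3-bromo-4-(dimethoxymethyl)benzyl]oxy}(tert-butyl)dimethylsilane
Conditions: NBS (1.0 equiv), NaHCO3, MeCN, 0 °C, dark
Reagents that add atoms: N-bromosuccinimide, O=C1CCC(=O)N1Br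
Why: Electrophilic aromatic bromination can only take one of the two equivalent free positions, each ortho to one benzyloxy group and para to the other, so the symmetry of 6 fixes the regiochemistry.

Step 5
Reactants: 7 {[2,6-bis(benzyloxy)-3-bromo-4-(dimethoxymethyl)benzyl]oxy}(tert-butyl)dimethylsilane
Product: 9 tert-butyl 2,4-bis(benzyloxy)-3-{[(tert-butyldimethylsilyl)oxy]methyl}-6-(dimethoxymethyl)benzoate, via aryllithium 8 (not isolated)
Conditions: n-BuLi, THF, −78 °C; Boc2O, −78 to 0 °C
Reagents that add atoms: di-tert-butyl dicarbonate, CC(C)(C)OC(=O)OC(=O)OC(C)(C)C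
Why: Bromine–lithium exchange is faster than any deprotonation at −78 °C, and the hindered aryllithium should be acylated once by the dicarbonate to give the tert-butyl benzoate directly.

Step 6
Reactants: 9 tert-butyl 2,4-bis(benzyloxy)-3-{[(tert-butyldimethylsilyl)oxy]methyl}-6-(dimethoxymethyl)benzoate
Product: 10 tert-butyl 3-{[(tert-butyldimethylsilyl)oxy]methyl}-6-(dimethoxymethyl)-2,4-dihydroxybenzoate (ring-B resorcinol)
Conditions: H2 (1 atm), 10% Pd/C, NaHCO3, EtOAc, rt
Reagents that add atoms: none
Why: Neutral hydrogenolysis should cleave both benzyl ethers and keep the acetal, silyl ether and tert-butyl ester, none of which would survive an acidic phenol deprotection.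

Step 7
Reactants: 11 2,2,6-trimethyl-4H-1,3-dioxin-4-one (2 equiv)
Product: 13 2,2-dimethyl-6-(2-oxopropyl)-4H-1,3-dioxin-4-one, via lithium dienolate 12 (not isolated)
Conditions: LiN(SiMe3)2 (2 equiv), THF, −78 °C; AcCl (1 equiv), −78 °C; aq. HCl
Reagents that add atoms: acetyl chloride, CC(=O)Cl
Why: Vinylogous deprotonation of the dioxinone methyl group and C-acylation of the dienolate (crossed Claisen condensation) should give the keto-dioxinone, the second equivalent of dienolate taking up its acidic proton.

Step 8
Reactants: 13 2,2-dimethyl-6-(2-oxopropyl)-4H-1,3-dioxin-4-one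
Product: 15 6-(2,4-dioxopentyl)-2,2-dimethyl-4H-1,3-dioxin-4-one, via dilithium dienolate 14 (not isolated)
Conditions: LiN(i-Pr)2 (2.2 equiv), THF, −78 °C; MeC(O)N(OMe)Me, −78 to −20 °C; cold aq. HCl; used promptly
Reagents that add atoms: N-methoxy-N-methylacetamide, CON(C)C(C)=O
Why: The dianion of the keto-dioxinone reacts at its terminal, more nucleophilic carbon with the Weinreb amide, whose chelated tetrahedral adduct blocks over-addition and releases the 1,3-diketone only on work-up.

Step 9
Reactants: 10 ring-B resorcinol; 15 6-(2,4-dioxopentyl)-2,2-dimethyl-4H-1,3-dioxin-4-one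
Product: 17 tert-butyl 3-{[(tert-butyldimethylsilyl)oxy]methyl}-6-(dimethoxymethyl)-2-hydroxy-4-[(3,5,7-trioxooctanoyl)oxy]benzoate (ring-B aryl 3,5,7-trioxooctanoate), via acylketene 16 (not isolated)
Conditions: toluene, 105 °C, 15 (1.4 equiv) added slowly to 10, short reaction time; concentrated and used at once
Reagents that add atoms: none
Why: Retro-hetero-Diels–Alder loss of acetone from the dioxinone gives the acylketene, which should be trapped by the non-chelated ring-B phenol para to the ester and not by the hydrogen-bonded phenol flanked by the ester and the CH2OTBS group.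

Step 10
Reactants: 17 ring-B aryl 3,5,7-trioxooctanoate
Product: 19 tert-butyl 3-{[(tert-butyldimethylsilyl)oxy]methyl}-4-[(2,4-dihydroxy-6-methylbenzoyl)oxy]-6-(dimethoxymethyl)-2-hydroxybenzoate (depside), via cyclic aldol 18 (not isolated)
Conditions: Et3N/AcOH buffer (2:1), CH2Cl2, 0 °C to rt; then AcOH (5 equiv), rt
Reagents that add atoms: none
Why: The amine–acetate buffer enolizes chain C-2, the methylene between the aryl ester and the C-3 ketone, and this enol adds to the C-7 methyl ketone to give carbinol 18 and the ring-A C1–C6 bond, after which β-elimination of water and enolization of the C-3 and C-5 carbonyls should give the aromatic 2,4-dihydroxy-6-methylbenzoate. The closest known reaction type is the biomimetic aldol aromatization of 3,5,7-triketo esters, reached from dioxinone-derived acylketenes, to resorcylates. Ring A closes in a 6-(enolexo)-exo-trig aldol. No stereocenter is kept, because the carbinol carbon of 18 becomes an sp2 ring carbon. The step needs the C-2 to C-7 aldol to beat the C-6 to C-1 Claisen closure, lactonization of the C-5 enol onto the ester to a 4-hydroxy-2-pyrone and E1cB loss of the ring-B aryloxide. The substrate secures this because the unhindered methyl ketone is the most electrophilic carbonyl within six-ring reach of the most acidic methylene while the ester carbonyl is shielded by the ortho CH2OTBS group, and the metal-free, weakly basic, aprotic medium avoids the chelated enolates and alkoxides that drive the Claisen and acyl-transfer modes.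

Step 11
Reactants: 19 depside
Product: 20 tert-butyl 3-{[(tert-butyldimethylsilyl)oxy]methyl}-4-[(3-formyl-2,4-dihydroxy-6-methylbenzoyl)oxy]-6-(dimethoxymethyl)-2-hydroxybenzoate
Conditions: MgCl2 (4 equiv), Et3N (8 equiv), paraformaldehyde (10 equiv), THF, 65 °C; cold aqueous citric acid (pH 5) work-up
Reagents that add atoms: paraformaldehyde (as formaldehyde), C=O
Why: Magnesium-phenoxide-directed ortho-formylation (Casnati–Skattebøl type) should deliver formaldehyde to ring-A C3, the only carbon ortho to two phenoxides, and hydride transfer to a second formaldehyde gives the aldehyde, while the free position of ring B is not ortho to a free phenol.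

Step 12
Reactants: 20 formyl depside
Product: 21 tert-butyl 9-{[(tert-butyldimethylsilyl)oxy]methyl}-6-(dimethoxymethyl)-4-formyl-3,8-dihydroxy-1-methyl-11-oxo-11H-dibenzo[b,e][1,4]dioxepine-7-carboxylate (depsidone; ring-A O2 bonded to ring-B C6)
Conditions: PhI(OAc)2 (1.05 equiv, slow addition), NaHCO3, (CF3)2CHOH/CH2Cl2, −20 to 0 °C, high dilution
Reagents that add atoms: none
Why: In this intramolecular oxidative phenol coupling, trivalent iodine activates the ring-B phenol, the ring-A C2 hydroxyl held close by the depside ester adds to ring-B C6 para to the phenol oxygen in a seven-membered closure, and tautomerization of the dienone restores the phenol, as in the biomimetic depside-to-depsidone closure.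

Step 13
Reactants: 21 depsidone
Product: 22 tert-butyl 4,6-diformyl-3,8-dihydroxy-9-(hydroxymethyl)-1-methyl-11-oxo-11H-dibenzo[b,e][1,4]dioxepine-7-carboxylate
Conditions: 48% aq. HF/MeCN (1:19), 0 °C to rt, polypropylene vessel
Reagents that add atoms: water, O
Why: Dilute aqueous HF should cleave the primary silyl ether and hydrolyse the dimethyl acetal in one operation, conditions under which the lactone and the tert-butyl ester are stable.

Step 14
Reactants: 22 hydroxymethyl diformyl depsidone; 23 mono-tert-butyl fumarate ((2E)-4-tert-butoxy-4-oxobut-2-enoic acid)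
Product: 24 tert-butyl 9-({[(2E)-4-tert-butoxy-4-oxobut-2-enoyl]oxy}methyl)-4,6-diformyl-3,8-dihydroxy-1-methyl-11-oxo-11H-dibenzo[b,e][1,4]dioxepine-7-carboxylate
Conditions: 23 (1.2 equiv), EDC·HCl (1.3 equiv), DMAP (0.1 equiv), CH2Cl2, 0 °C
Reagents that add atoms: none
Why: Steglich-type carbodiimide esterification should acylate the primary benzylic alcohol selectively, since both phenols are tied up in six-membered hydrogen bonds to ortho carbonyl groups.

Step 15
Reactants: 24 fumarate diester
Product: 26 racemic lactol (the target constitution, unresolved at the lactol carbon), via formyl diacid 25 (not isolated)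
Conditions: TFA/CH2Cl2 (1:3), 0 °C to rt; evaporation, trituration
Reagents that add atoms: none
Why: Acidolysis of both tert-butyl esters frees the ring-B carboxylic acid next to the C5 formyl group, and ring-chain tautomerization should close the hydroxyphthalide, as the racemate because no chiral influence is present.

Step 16
Reactants: 26 racemic lactol
Product: 27 alkaloid salt of the fumarate carboxylate with (R) configuration at the lactol carbon
Conditions: cinchonidine or cinchonine (1.0 equiv, the one that gives the (R)-lactol), acetone/MeCN, 40 °C to rt, slurry aged with stirring and slow concentration; filtration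
Reagents that add atoms: cinchonidine or cinchonine, C=CC1CN2CCC1CC2C(O)c1ccnc2ccccc12
Why: Proposed new method: the fumaric acid terminus, the strongest acid of 26, pairs with the quinuclidine nitrogen while the lactol carbon keeps epimerizing in solution by ring-chain tautomerism through the open ortho-formyl benzoate (catalysed by the ammonium carboxylate buffer), so the less soluble diastereomeric salt, by choice of alkaloid the one with the (R)-lactol, is fed from its epimer until the solid is a single diastereomer, the stereocentre being set under thermodynamic control by the chiral cation in the lattice; the closest known reaction type is the crystallization-induced diastereomer transformation of configurationally labile acids as alkaloid salts and the crystallization-driven epimerization of γ-alkoxybutenolide acetals bearing a chiral alkoxy group.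

Step 17
Reactants: 27 alkaloid salt
Product: 28 target, (R)-lactol
Conditions: 0.5 M aq. HCl, EtOAc, 0 °C, fast phase separation; Na2SO4; concentration below 5 °C; precipitation with cold heptane; stored cold as the solid
Reagents that add atoms: none
Why: Proton transfer from the mineral acid frees the carboxylic acid, and at 0 °C and low pH, without the carboxylate buffer, ring opening of the lactol should be slow enough to collect the (R)-configured solid before it equilibrates.

**Compound list**

1 | 3,5-bis(benzyloxy)benzaldehyde | O=Cc1cc(OCc2ccccc2)cc(OCc2ccccc2)c1 | starting material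
2 | 1,3-bis(benzyloxy)-5-(dimethoxymethyl)benzene | COC(OC)c1cc(OCc2ccccc2)cc(OCc2ccccc2)c1 | intermediate
3 | [2,6-bis(benzyloxy)-4-(dimethoxymethyl)phenyl]lithium | [Li]c1c(OCc2ccccc2)cc(C(OC)OC)cc1OCc1ccccc1 | intermediate
4 | 2,6-bis(benzyloxy)-4-(dimethoxymethyl)benzaldehyde | O=Cc1c(OCc2ccccc2)cc(C(OC)OC)cc1OCc1ccccc1 | intermediate
5 | [2,6-bis(benzyloxy)-4-(dimethoxymethyl)phenyl]methanol | OCc1c(OCc2ccccc2)cc(C(OC)OC)cc1OCc1ccccc1 | intermediate
6 | tert-butyl{[2,6-bis(benzyloxy)-4-(dimethoxymethyl)benzyl]oxy}dimethylsilane | CC(C)(C)[Si](C)(C)OCc1c(OCc2ccccc2)cc(C(OC)OC)cc1OCc1ccccc1 | intermediate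
7 | {[2,6-bis(benzyloxy)-3-bromo-4-(dimethoxymethyl)benzyl]oxy}(tert-butyl)dimethylsilane | CC(C)(C)[Si](C)(C)OCc1c(OCc2ccccc2)cc(C(OC)OC)c(Br)c1OCc1ccccc1 | intermediate
8 | aryllithium from 7 (lithium in place of bromine) | CC(C)(C)[Si](C)(C)OCc1c(OCc2ccccc2)cc(C(OC)OC)c([Li])c1OCc1ccccc1 | intermediate
9 | tert-butyl 2,4-bis(benzyloxy)-3-{[(tert-butyldimethylsilyl)oxy]methyl}-6-(dimethoxymethyl)benzoate | CC(C)(C)[Si](C)(C)OCc1c(OCc2ccccc2)cc(C(OC)OC)c(C(=O)OC(C)(C)C)c1OCc1ccccc1 | intermediate
10 | tert-butyl 3-{[(tert-butyldimethylsilyl)oxy]methyl}-6-(dimethoxymethyl)-2,4-dihydroxybenzoate (ring-B resorcinol) | CC(C)(C)[Si](C)(C)OCc1c(O)cc(C(OC)OC)c(C(=O)OC(C)(C)C)c1O | intermediate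
11 | 2,2,6-trimethyl-4H-1,3-dioxin-4-one | CC1=CC(=O)OC(C)(C)O1 | starting material
12 | lithium dienolate of 11 | C=C1C=C(O[Li])OC(C)(C)O1 | intermediate
13 | 2,2-dimethyl-6-(2-oxopropyl)-4H-1,3-dioxin-4-one | CC(=O)CC1=CC(=O)OC(C)(C)O1 | intermediate
14 | dilithium dienolate of 13 | C=C(O[Li])C=C1C=C(O[Li])OC(C)(C)O1 | intermediate
15 | 6-(2,4-dioxopentyl)-2,2-dimethyl-4H-1,3-dioxin-4-one | CC(=O)CC(=O)CC1=CC(=O)OC(C)(C)O1 | intermediate
16 | 3,5,7-trioxooct-1-en-1-one (acylketene) | CC(=O)CC(=O)CC(=O)C=C=O | intermediate
17 | tert-butyl 3-{[(tert-butyldimethylsilyl)oxy]methyl}-6-(dimethoxymethyl)-2-hydroxy-4-[(3,5,7-trioxooctanoyl)oxy]benzoate (key-step precursor) | CC(=O)CC(=O)CC(=O)CC(=O)Oc1cc(C(OC)OC)c(C(=O)OC(C)(C)C)c(O)c1CO[Si](C)(C)C(C)(C)C | intermediate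
18 | ring-B aryl 2-hydroxy-2-methyl-4,6-dioxocyclohexane-1-carboxylate (cyclic aldol, isomer mixture) | CC1(O)CC(=O)CC(=O)C1C(=O)Oc1cc(C(OC)OC)c(C(=O)OC(C)(C)C)c(O)c1CO[Si](C)(C)C(C)(C)C | intermediate
19 | tert-butyl 3-{[(tert-butyldimethylsilyl)oxy]methyl}-4-[(2,4-dihydroxy-6-methylbenzoyl)oxy]-6-(dimethoxymethyl)-2-hydroxybenzoate (depside, key-step product) | Cc1cc(O)cc(O)c1C(=O)Oc1cc(C(OC)OC)c(C(=O)OC(C)(C)C)c(O)c1CO[Si](C)(C)C(C)(C)C | intermediate
20 | tert-butyl 3-{[(tert-butyldimethylsilyl)oxy]methyl}-4-[(3-formyl-2,4-dihydroxy-6-methylbenzoyl)oxy]-6-(dimethoxymethyl)-2-hydroxybenzoate | Cc1cc(O)c(C=O)c(O)c1C(=O)Oc1cc(C(OC)OC)c(C(=O)OC(C)(C)C)c(O)c1CO[Si](C)(C)C(C)(C)C | intermediate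
21 | tert-butyl 9-{[(tert-butyldimethylsilyl)oxy]methyl}-6-(dimethoxymethyl)-4-formyl-3,8-dihydroxy-1-methyl-11-oxo-11H-dibenzo[b,e][1,4]dioxepine-7-carboxylate | Cc1cc(O)c(C=O)c2c1C(=O)Oc1c(CO[Si](C)(C)C(C)(C)C)c(O)c(C(=O)OC(C)(C)C)c(C(OC)OC)c1O2 | intermediate
22 | tert-butyl 4,6-diformyl-3,8-dihydroxy-9-(hydroxymethyl)-1-methyl-11-oxo-11H-dibenzo[b,e][1,4]dioxepine-7-carboxylate | Cc1cc(O)c(C=O)c2c1C(=O)Oc1c(CO)c(O)c(C(=O)OC(C)(C)C)c(C=O)c1O2 | intermediate
23 | mono-tert-butyl fumarate, (2E)-4-tert-butoxy-4-oxobut-2-enoic acid | OC(=O)/C=C/C(=O)OC(C)(C)C | starting material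
24 | tert-butyl 9-({[(2E)-4-tert-butoxy-4-oxobut-2-enoyl]oxy}methyl)-4,6-diformyl-3,8-dihydroxy-1-methyl-11-oxo-11H-dibenzo[b,e][1,4]dioxepine-7-carboxylate | Cc1cc(O)c(C=O)c2c1C(=O)Oc1c(COC(=O)/C=C/C(=O)OC(C)(C)C)c(O)c(C(=O)OC(C)(C)C)c(C=O)c1O2 | intermediate
25 | 9-({[(2E)-3-carboxyprop-2-enoyl]oxy}methyl)-4,6-diformyl-3,8-dihydroxy-1-methyl-11-oxo-11H-dibenzo[b,e][1,4]dioxepine-7-carboxylic acid (open formyl diacid) | Cc1cc(O)c(C=O)c2c1C(=O)Oc1c(COC(=O)/C=C/C(=O)O)c(O)c(C(=O)O)c(C=O)c1O2 | intermediate
26 | racemic lactol: depsidone with ring-A 3-CHO, 4-OH and 6-CH3, ring-B C2 CH2O–CO–CH=CH–CO2H (E), C3 OH and a C4/C5-fused 3-hydroxyphthalide, unresolved at the lactol carbon | Cc1cc(O)c(C=O)c2c1C(=O)Oc1c(COC(=O)/C=C/C(=O)O)c(O)c3c(c1O2)C(O)OC3=O | intermediate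
27 | alkaloid salt of the fumarate carboxylate of the (R)-lactol (alkaloid configuration not encoded in the SMILES) | Cc1cc(O)c(C=O)c2c1C(=O)Oc1c(COC(=O)/C=C/C(=O)[O-])c(O)c3c(c1O2)[C@H](O)OC3=O.C=CC1C[NH+]2CCC1CC2C(O)c1ccnc2ccccc12 | intermediate
28 | target: constitution of 26 with (R) configuration at the lactol carbon of the hydroxyphthalide | Cc1cc(O)c(C=O)c2c1C(=O)Oc1c(COC(=O)/C=C/C(=O)O)c(O)c3c(c1O2)[C@H](O)OC3=O | target

**Step count**

Total: 17 steps. Longest linear sequence: 15 steps (from 1 through steps 1–6 and 9–17); the dioxinone branch (steps 7–8) joins at step 9.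

**Steps most likely to fail**

Step 16. The two diastereomeric salts may differ too little in solubility or co-crystallize. Epimerization of the lactol in the mother liquor may be too slow to feed the crystal. The base may trigger loss of the benzylic fumarate through an ortho-quinone methide. The lactol may also equilibrate while the acid is being freed in step 17. The fallback uses known chemistry and sets out from 26: the racemate is resolved by preparative enantioselective chromatography on an immobilized polysaccharide chiral stationary phase (supercritical CO2 with an acidified aprotic co-solvent, cooled column). The fraction of the (R)-enantiomer is evaporated cold and precipitated. This arrives at 28 and bypasses 27; it makes no new compound (F0).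

Step 12. All three phenols are hydrogen-bonded and electron-poor, so oxidation may be sluggish. The ring-A oxygen may add at the substituted ortho carbon C2 of ring B instead of C6. The p-aryloxyphenol product may be oxidized further to a quinone. Intermolecular coupling or acid-induced loss of the acetal may compete. The fallback replaces the oxidation by a halide-based ether synthesis and sets out from 10. NBS brominates the only free ring position (ring-B C6) to give the bromo resorcinol F1. F1 traps acylketene 16 from 15 to give the bromo triketo ester F2. The buffered aldol aromatization proceeds through the bromo cyclic aldol F3 to the bromo depside F4. MgCl2/Et3N/paraformaldehyde formylation gives the bromo formyl depside F5. An intramolecular Ullmann diaryl ether synthesis (CuI, N,N-dimethylglycine, Cs2CO3, dioxane, 90 °C) then joins ring-A O2 to ring-B C6 and comes back to the route at 21.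

Step 10. The C-2 enolate may expel the ring-B aryloxide (E1cB) and the regenerated acylketene may close to the pyrone. Claisen closure onto the aryl ester may outrun the aldol. The same leak can already set in during the hot trapping of step 9. The fallback forms ring A before the ester bond and sets out from 10. Commercial methyl orsellinate is benzylated (BnBr, K2CO3, DMF) to methyl 2,4-bis(benzyloxy)-6-methylbenzoate F6 and saponified (KOH, aqueous DMSO, heat) to 2,4-bis(benzyloxy)-6-methylbenzoic acid F7. F7 is condensed with the para phenol of 10 (DCC, cat. DMAP, CH2Cl2–toluene) to the dibenzyl depside F8. Hydrogenolysis (H2, Pd/C, EtOAc) removes both benzyl groups and comes back to the route at 19.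

Further compounds
F0 | step 16 | none | none
F1 | step 12 | tert-butyl 5-bromo-3-{[(tert-butyldimethylsilyl)oxy]methyl}-6-(dimethoxymethyl)-2,4-dihydroxybenzoate | CC(C)(C)[Si](C)(C)OCc1c(O)c(Br)c(C(OC)OC)c(C(=O)OC(C)(C)C)c1O
F2 | step 12 | bromo triketo ester: 17 with bromine on ring-B C6 | CC(=O)CC(=O)CC(=O)CC(=O)Oc1c(Br)c(C(OC)OC)c(C(=O)OC(C)(C)C)c(O)c1CO[Si](C)(C)C(C)(C)C
F3 | step 12 | bromo cyclic aldol: 18 with bromine on ring-B C6 | CC1(O)CC(=O)CC(=O)C1C(=O)Oc1c(Br)c(C(OC)OC)c(C(=O)OC(C)(C)C)c(O)c1CO[Si](C)(C)C(C)(C)C
F4 | step 12 | bromo depside: 19 with bromine on ring-B C6 | Cc1cc(O)cc(O)c1C(=O)Oc1c(Br)c(C(OC)OC)c(C(=O)OC(C)(C)C)c(O)c1CO[Si](C)(C)C(C)(C)C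
F5 | step 12 | bromo formyl depside: 20 with bromine on ring-B C6 | Cc1cc(O)c(C=O)c(O)c1C(=O)Oc1c(Br)c(C(OC)OC)c(C(=O)OC(C)(C)C)c(O)c1CO[Si](C)(C)C(C)(C)C
F6 | step 10 | methyl 2,4-bis(benzyloxy)-6-methylbenzoate | COC(=O)c1c(C)cc(OCc2ccccc2)cc1OCc1ccccc1
F7 | step 10 | 2,4-bis(benzyloxy)-6-methylbenzoic acid | OC(=O)c1c(C)cc(OCc2ccccc2)cc1OCc1ccccc1
F8 | step 10 | dibenzyl depside: 19 with both ring-A hydroxyls as benzyl ethers | Cc1cc(OCc2ccccc2)cc(OCc2ccccc2)c1C(=O)Oc1cc(C(OC)OC)c(C(=O)OC(C)(C)C)c(O)c1CO[Si](C)(C)C(C)(C)C
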